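**Retrosynthetic overview**
- The target is a 7-oxo-8β-acetoxy labdane whose 9α-oxygen is spiro-linked to C13 of a 2,3-dihydrofuran. The last disconnection is the O9–C13 bond of the oxolane ring, made by a Pd(II) Wacker-type oxidative spirocyclization of a 9α-hydroxy 3-alkyl-2,5-dihydrofuran.
- Enabling feature: C13 is a tertiary allylic ether carbon and the enol-ether bond C14=C15 sits next to it in the oxygen ring (C13–C14=C15–O–C16). This 3-alkoxy-2,3-dihydrofuran is the allylic-transposition product of a C13=C14 2,5-dihydrofuran. O9 is 1,4 to C13 through C11–C12 (5-exo), and once C13 is quaternary only C15 carries β-hydrogens.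
- Ring B triad (C7=O, 8β-OAc, 9α-O): α-epoxidation of a Δ8(9) alkene, then the 7β-acetate opens the epoxide at C8 with inversion and hands its acetyl group to O8; oxidation of the freed 7-OH follows.
- Side chain: C12–C13 by sp3–sp2 Negishi coupling with 2,5-dihydrofuran-3-yl triflate; the decalin (C5, C10) is bought as (+)-sclareolide.
- Ring order: A/B bought, dihydrofuran attached by coupling, spiro oxolane closed last.

Key step: step 11

Remark: labdane numbering is used (C7 ketone, C8 OAc/CH3, C9 and C13 spiro carbons, C14=C15 enol ether, C16 ring CH2); α/β refer to the usual drawing with the C10 methyl β. The vinyl triflate is assumed not to be a catalogue item and is made in step 6.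

**Step 1**
Reactants: 1 (+)-sclareolide
Product: 2 methyl 13,14,15,16-tetranorlabd-8-en-12-oate
Conditions: conc. H2SO4, MeOH, 65 °C
Reagents that add atoms: methanol, CO
Why: Acid-catalysed lactone methanolysis with E1 dehydration (Fischer esterification/E1) should ionise the tertiary C8–O bond and, by loss of H9, give the thermodynamically preferred tetrasubstituted Δ8(9) alkene with C5 and C10 untouched.

**Step 2**
Reactants: 2 methyl 13,14,15,16-tetranorlabd-8-en-12-oate
Product: 3 methyl 7-oxo-13,14,15,16-tetranorlabd-8-en-12-oate
Conditions: Rh2(cap)4 (1 mol %), t-BuOOH (70% aq.), DCE, 40 °C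
Reagents that add atoms: tert-butyl hydroperoxide, CC(C)(C)OO
Why: Dirhodium-caprolactamate/TBHP allylic oxidation should turn the ring allylic methylene C7 into the conjugated enone, because the competing allylic C11–H bonds are α to the ester and polarity-mismatched for the electrophilic tert-butylperoxyl radical.

**Step 3**
Reactants: 3 methyl 7-oxo-13,14,15,16-tetranorlabd-8-en-12-oate
Product: 4 13,14,15,16-tetranorlabd-8-ene-7β,12-diol
Conditions: LiAlH4, THF, −78 → 0 °C
Reagents that add atoms: none
Why: Hydride reduction should take the ester to the primary alcohol and the enone 1,2 (the β-carbon C9 is fully substituted), with axial hydride delivery from the α face, anti to the axial C6–Hβ bond, setting the equatorial 7β-hydroxyl.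

**Step 4**
Reactants: 4 13,14,15,16-tetranorlabd-8-ene-7β,12-diol
Product: 5 12-iodo-13,14,15,16-tetranorlabd-8-en-7β-ol
Conditions: I2, PPh3, imidazole, CH2Cl2, 0 °C
Reagents that add atoms: iodine, II
Why: Garegg–Samuelsson (Appel-type) iodination should select the unhindered primary hydroxyl over the secondary allylic one next to the tetrasubstituted alkene, leaving C7 unchanged.

**Step 5**
Reactants: 5 12-iodo-13,14,15,16-tetranorlabd-8-en-7β-ol
Product: 6 12-iodo-13,14,15,16-tetranorlabd-8-en-7β-yl acetate
Conditions: Ac2O, Et3N, DMAP (cat.), CH2Cl2, 0 °C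
Reagents that add atoms: acetic anhydride, CC(=O)OC(C)=O
Why: DMAP-catalysed acylation installs the 7β-acetate that later acts as the internal nucleophile delivering the acetyl group to O8.

**Step 6**
Reactants: 7 dihydrofuran-3(2H)-one
Product: 9 2,5-dihydrofuran-3-yl trifluoromethanesulfonate, via lithium enolate 8 (not isolated)
Conditions: LiHMDS, THF, −78 °C; then PhNTf2, −78 → 0 °C
Reagents that add atoms: N-phenyl-bis(trifluoromethanesulfonimide), O=S(=O)(N(c1ccccc1)S(=O)(=O)C(F)(F)F)C(F)(F)F
Why: Kinetic enolisation away from the ring oxygen (the α-alkoxy enolate is disfavoured) followed by O-sulfonylation (enol triflate formation) should give the 2,5-dihydro regioisomer.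

**Step 7**
Reactants: 6 12-iodo-13,14,15,16-tetranorlabd-8-en-7β-yl acetate; 9 2,5-dihydrofuran-3-yl trifluoromethanesulfonate
Product: 11 15,16-epoxylabda-8,13-dien-7β-yl acetate, via alkylzinc iodide 10 (not isolated)
Conditions: Zn dust (TMSCl/1,2-dibromoethane-activated), DMA, 40 °C; then 9, Pd(PPh3)4 (5 mol %), THF, 50 °C
Reagents that add atoms: none
Why: Zinc insertion into the primary C–I bond and Negishi sp3–sp2 coupling with the vinyl triflate should forge C12–C13, since the primary alkylzinc transmetalates faster than it β-eliminates and the allylic acetate on the tetrasubstituted alkene is too hindered to ionise with Pd(0).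

**Step 8**
Reactants: 11 15,16-epoxylabda-8,13-dien-7β-yl acetate
Product: 12 8α,9α:15,16-diepoxylabd-13-en-7β-yl acetate
Conditions: m-CPBA (1.05 equiv), NaHCO3, CH2Cl2, −20 → 0 °C
Reagents that add atoms: m-chloroperoxybenzoic acid, OOC(=O)c1cccc(Cl)c1
Why: Prilezhaev epoxidation should occur at the electron-rich tetrasubstituted Δ8(9) bond rather than at the dihydrofuran alkene (deactivated by two allylic C–O bonds) and from the α face, opposite the axial C10 methyl and the 7β-acetate, setting C9–O α (final) and C8–O α (to be inverted).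

**Step 9**
Reactants: 12 8α,9α:15,16-diepoxylabd-13-en-7β-yl acetate
Product: 13 8β-acetoxy-15,16-epoxylabd-13-ene-7β,9α-diol
Conditions: HClO4 (cat.), H2O (5 equiv), THF, 0 °C; then NaHCO3
Reagents that add atoms: water, O
Why: In an acid-catalysed epoxide opening with anchimeric assistance, the 7β-acetate carbonyl attacks C8 from the β face (Fürst–Plattner trans-diaxial opening, inversion at C8, 9α-OH released) to a cis-fused 1,3-dioxolan-2-ylium ion, whose hydration and hemiorthoester collapse should leave the acetyl on the axial O8 and free the equatorial 7β-OH.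

**Step 10**
Reactants: 13 8β-acetoxy-15,16-epoxylabd-13-ene-7β,9α-diol
Product: 14 8β-acetoxy-9α-hydroxy-15,16-epoxylabd-13-en-7-one
Conditions: Dess–Martin periodinane, NaHCO3, CH2Cl2, 0 → 23 °C
Reagents that add atoms: none
Why: Dess–Martin oxidation converts the only secondary alcohol into the C7 ketone under buffered conditions, the tertiary 9α-OH and the tertiary acetate being inert and C8 having no α-hydrogen to epimerise.

**Step 11**
Reactants: 14 8β-acetoxy-9α-hydroxy-15,16-epoxylabd-13-en-7-one
Product: 15 8β-acetoxy-9α,13R:15,16-diepoxylabd-14-en-7-one (target)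
Conditions: PdCl2(MeCN)2 (10 mol %), 1,4-benzoquinone (1.5 equiv), 2,6-di-tert-butyl-4-methylpyridine (0.5 equiv), 3 Å MS, THF, 23 °C
Reagents that add atoms: none
Why: Pd(II) binds the C13=C14 bond of the 2,5-dihydrofuran on the face away from the decalin, the 9α-hydroxyl (1,4 to C13 through C11–C12) adds anti at the more substituted C13 and closes the oxolane 5-exo-trig, and the C14–Pd alkyl, whose only β-hydrogens are on C15 because C13 is now quaternary, loses Pd–H to place the double bond at C14=C15 while benzoquinone returns Pd(0) to Pd(II). The closest known reaction type is the Wacker-type oxidative cyclization of alkenols at trisubstituted alkenes, which gives cyclic ethers with a fully substituted O-bearing carbon and a transposed double bond. In one operation the step forms the O9–C13 bond, the spiro oxolane ring and the C13 stereocentre, and turns a robust allyl ether into the acid-labile enol ether without any acid-mediated step. C13 is set by substrate control: in the anti-oxypalladation expected for chloride-ligated Pd, the compact trigonal C14 terminus should sit under the rigid C1/C5 flank (axial H1α, H5α) and the C16 methylene under the C7/C8 flank flattened by the C7 carbonyl, which is 13R, but this bias is expected to be modest. Regioselectivity (5-exo at C13 over 6-endo at C14), the single direction of β-hydride elimination and chemoselectivity (a tertiary alcohol cannot be oxidised) are secured by the substrate, and the hindered pyridine keeps the medium non-acidic so that the 3-alkoxy-2,3-dihydrofuran does not ionise and aromatise.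

**Compound list**
1 | (+)-sclareolide (8α,12-olide of the normal labdane series, 10β-CH3, 5α-H) | CC1(CCC[C@]2([C@H]1CC[C@@]3([C@@H]2CC(=O)O3)C)C)C | starting material
2 | methyl 13,14,15,16-tetranorlabd-8-en-12-oate (tetrasubstituted Δ8(9) ester) | COC(=O)CC1=C(C)CC[C@H]2C(C)(C)CCC[C@]12C | intermediate
3 | methyl 7-oxo-13,14,15,16-tetranorlabd-8-en-12-oate | COC(=O)CC1=C(C)C(=O)C[C@H]2C(C)(C)CCC[C@]12C | intermediate
4 | 13,14,15,16-tetranorlabd-8-ene-7β,12-diol | OCCC1=C(C)[C@@H](O)C[C@H]2C(C)(C)CCC[C@]12C | intermediate
5 | 12-iodo-13,14,15,16-tetranorlabd-8-en-7β-ol | ICCC1=C(C)[C@@H](O)C[C@H]2C(C)(C)CCC[C@]12C | intermediate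
6 | 12-iodo-13,14,15,16-tetranorlabd-8-en-7β-yl acetate | ICCC1=C(C)[C@@H](OC(C)=O)C[C@H]2C(C)(C)CCC[C@]12C | intermediate
7 | dihydrofuran-3(2H)-one | O=C1CCOC1 | starting material
8 | lithium 2,5-dihydrofuran-3-olate | [Li]OC1=CCOC1 | intermediate (not isolated)
9 | 2,5-dihydrofuran-3-yl trifluoromethanesulfonate | O=S(=O)(OC1=CCOC1)C(F)(F)F | intermediate
10 | (7β-acetoxy-13,14,15,16-tetranorlabd-8-en-12-yl)zinc iodide | I[Zn]CCC1=C(C)[C@@H](OC(C)=O)C[C@H]2C(C)(C)CCC[C@]12C | intermediate (not isolated)
11 | 15,16-epoxylabda-8,13-dien-7β-yl acetate (2,5-dihydrofuran-3-yl at C12) | CC(=O)O[C@H]1C[C@H]2C(C)(C)CCC[C@]2(C)C(CCC2=CCOC2)=C1C | intermediate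
12 | 8α,9α:15,16-diepoxylabd-13-en-7β-yl acetate | CC(=O)O[C@H]1C[C@H]2C(C)(C)CCC[C@]2(C)[C@]2(CCC3=CCOC3)O[C@]12C | intermediate
13 | 8β-acetoxy-15,16-epoxylabd-13-ene-7β,9α-diol | CC(=O)O[C@@]1(C)[C@@H](O)C[C@H]2C(C)(C)CCC[C@]2(C)[C@@]1(O)CCC1=CCOC1 | intermediate
14 | 8β-acetoxy-9α-hydroxy-15,16-epoxylabd-13-en-7-one | CC(=O)O[C@@]1(C)C(=O)C[C@H]2C(C)(C)CCC[C@]2(C)[C@@]1(O)CCC1=CCOC1 | intermediate
15 | 8β-acetoxy-9α,13R:15,16-diepoxylabd-14-en-7-one | CC(=O)O[C@@]1(C)C(=O)C[C@H]2C(C)(C)CCC[C@]2(C)[C@@]12CC[C@]1(C=COC1)O2 | target

**Step count**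
Total steps: 11. Longest linear sequence: 10 steps (steps 1–5 and 7–11, from 1); step 6 is a one-step branch.

**Steps most likely to fail**

1. Step 11. The decalin may discriminate the two alkene faces only weakly, giving poor facial selectivity at C13. The new allylic C13–O bond may also ionise under traces of acid with aromatisation to the furan, or Pd may dehydrogenate the dihydrofuran. The fallback sets out from 14 and returns at 15. Iodoetherification (I2, NaHCO3, MeCN, 0 °C; anti addition, 5-exo at C13, no acid present) should give 8β-acetoxy-14-iodo-9α,13:15,16-diepoxylabdan-7-one F1, a stable compound at which C13 epimers can be separated. E2 dehydroiodination (DBU, toluene, 80 °C), for which C15 carries the only β-hydrogens, then delivers 15 under basic conditions.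

2. Step 9. The acetyl group may end on the secondary O7 (wrong sense of hemiorthoester collapse or acyl migration on work-up), water may open the epoxide directly, or the C9 cation may trigger a skeletal shift. The fallback sets out from 12 and returns at 14. The epoxide is opened as in step 9 and the crude product, whatever the position of its acetyl group, is methanolysed (K2CO3, MeOH, 23 °C) to 15,16-epoxylabd-13-ene-7β,8β,9α-triol F2. TPAP/NMO oxidises its only secondary hydroxyl to 8β,9α-dihydroxy-15,16-epoxylabd-13-en-7-one F3. The α-ketol 8-OH, the less encumbered of the two tertiary hydroxyls, is then acetylated (Ac2O, DMAP, Et3N, CH2Cl2, 40 °C) to give 14.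

3. Step 7. The homoallylic organozinc may form sluggishly or be lost by protodemetalation or β-hydride elimination, or Pd(0) may ionise the allylic acetate. The fallback sets out from 6 and returns at 11. E2 elimination (DBU, toluene, 60 °C) gives 13,14,15,16-tetranorlabda-8,11-dien-7β-yl acetate F4. 9-BBN hydroborates its terminal vinyl group at C12 to the B-alkyl-9-borabicyclo[3.3.1]nonane F5, used in situ. B-alkyl Suzuki–Miyaura coupling with 9 (PdCl2(dppf), aq. K3PO4, DMF, 50 °C) then gives 11.

**Further compounds**
F1 | step 11 | 8β-acetoxy-14-iodo-9α,13:15,16-diepoxylabdan-7-one (C13 as in the target, iodine anti to O9) | CC(=O)O[C@@]1(C)C(=O)C[C@H]2C(C)(C)CCC[C@]2(C)[C@@]12CC[C@]1([C@@H](I)COC1)O2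
F2 | step 9 | 15,16-epoxylabd-13-ene-7β,8β,9α-triol | O[C@@]1(C)[C@@H](O)C[C@H]2C(C)(C)CCC[C@]2(C)[C@@]1(O)CCC1=CCOC1
F3 | step 9 | 8β,9α-dihydroxy-15,16-epoxylabd-13-en-7-one | O[C@@]1(C)C(=O)C[C@H]2C(C)(C)CCC[C@]2(C)[C@@]1(O)CCC1=CCOC1
F4 | step 7 | 13,14,15,16-tetranorlabda-8,11-dien-7β-yl acetate | CC(=O)O[C@H]1C[C@H]2C(C)(C)CCC[C@]2(C)C(C=C)=C1C
F5 | step 7 | 9-(7β-acetoxy-13,14,15,16-tetranorlabd-8-en-12-yl)-9-borabicyclo[3.3.1]nonane | CC(=O)O[C@H]1C[C@H]2C(C)(C)CCC[C@]2(C)C(CCB2C3CCCC2CCC3)=C1C
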